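**Plan**

- Retrosynthesis: the C14 methacrylate, C1 acetate and C6 silyl ether are adjusted last. The lactone carbonyl C12 is removed as CO (bonds C11–C12 and C12–O8). The carbocycle is cut at C6–C7 and C8–C9 (Diels–Alder), and the diene at C5–C10 back to (S)-citronellal.
- Forward: the α-carbon of citronellal (C5) is joined to C10 by aza-enolate addition and Peterson olefination, and the aldehyde becomes the (1E)-siloxy diene C6=C5–C10=C9. The six-membered ring is closed first by [4+2], the γ-lactone second by Pd/CO. The side-chain olefin is then cut to give C1–OAc, and C14 is esterified.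
- Stereochemistry: C4 comes from (S)-citronellal. C6, C7 and C8 arise together from the endo, ortho addition of the (E)-diene to an (E)-β-boryl enone under an (R)-oxazaborolidinium catalyst. C8–O comes from stereoretentive C–B oxidation.
- Enabling feature: ring C5–C10 is a cyclohexene whose only C=C (tetrasubstituted C5=C10) lies between O-bearing C6 and C9H2, with C7–C11 cis to C6–O and trans to C8–O. This is the retron of a 1-oxy-diene plus (E)-acyl-vinylboronate cycloaddition: C11/C13 are the acetyl group of the dienophile and boron is the masked lactone oxygen.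

Key step: step 7

Remark: atom labels follow seco-eudesmane numbering. Ring C5 (bears the side chain), C6 (OH), C7, C8 (lactone O), C9, C10 (bears C14H2O); side chain C4 (methyl C15), C3, C2, C1 (OAc); lactone C11 (=C13H2), C12 (C=O). TBS = tert-butyldimethylsilyl, TIPS = triisopropylsilyl, Bpin = 4,4,5,5-tetramethyl-1,3,2-dioxaborolan-2-yl. Compounds 1, 3 and 9 are taken as commercial.

**Route**

Step 1
Reactants: 1 methyl 2-[(tert-butyldimethylsilyl)oxy]acetate
Product: 2 1-[(tert-butyldimethylsilyl)oxy]-3-(trimethylsilyl)propan-2-one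
Conditions: Me3SiCH2Li (2.2 equiv), pentane/THF, −78 → 0 °C; aq. NH4Cl, −78 °C; used crude
Reagents that add atoms: (trimethylsilyl)methyllithium, [Li]C[Si](C)(C)C
Why: Acyl substitution of the ester by the α-silyl carbanion should stop at the ketone because the α-silyl ketone is deprotonated at once by the second equivalent (known route to α-silyl ketones); no stereocentre is involved.

Step 2
Reactants: 3 (S)-citronellal
Product: 4 (E)-N-tert-butyl-(3S)-3,7-dimethyloct-6-en-1-imine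
Conditions: t-BuNH2, MgSO4, CH2Cl2, rt
Reagents that add atoms: tert-butylamine, CC(C)(C)N
Why: Simple aldimine condensation that prepares the aldehyde α-carbon (C5) for clean metalation; the C4 centre is β to the C=N bond and is not touched.

Step 3
Reactants: 4 (E)-N-tert-butyl-(3S)-3,7-dimethyloct-6-en-1-imine; 2 1-[(tert-butyldimethylsilyl)oxy]-3-(trimethylsilyl)propan-2-one
Product: 7 (3S)-2-[3-[(tert-butyldimethylsilyl)oxy]prop-1-en-2-yl]-3,7-dimethyloct-6-enal (C2 epimers), via lithium β-silyl alkoxide 5 (not isolated), via β,γ-unsaturated aldimine 6 (not isolated)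
Conditions: LDA, THF, −78 → 0 °C; 2, −78 °C; KOt-Bu, −78 → 0 °C; aq. AcOH/NaOAc (pH 4.5), 0 °C
Reagents that add atoms: water, O
Why: Directed (Wittig-type) aldol addition of the lithiated aldimine to the ketone followed by Peterson olefination, in which the Me3Si group dictates that the new double bond is the terminal C10=C9 one; buffered hydrolysis should free the β,γ-unsaturated aldehyde, whose C5 epimer mixture is erased in step 4.

Step 4
Reactants: 7 (3S)-2-[3-[(tert-butyldimethylsilyl)oxy]prop-1-en-2-yl]-3,7-dimethyloct-6-enal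
Product: 8 triisopropyl{[(1E)-3-{[(tert-butyldimethylsilyl)oxy]methyl}-2-[(2S)-6-methylhept-5-en-2-yl]buta-1,3-dien-1-yl]oxy}silane
Conditions: TIPSOTf, Et3N, CH2Cl2, −78 → 0 °C; used promptly
Reagents that add atoms: triisopropylsilyl trifluoromethanesulfonate, CC(C)[Si](OS(=O)(=O)C(F)(F)F)(C(C)C)C(C)C
Why: Soft enolisation removes the doubly activated C5–H regiospecifically to give the conjugated silyl dienol ether; the (1E) isomer (O cis to the C4–H side) should prevail by allylic strain, and any (1Z) isomer cannot reach the s-cis conformation and stays inert in step 7.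

Step 5
Reactants: 9 but-3-yn-2-ol
Product: 10 (E)-4-(4,4,5,5-tetramethyl-1,3,2-dioxaborolan-2-yl)but-3-en-2-ol
Conditions: B2pin2, CuCl (5 mol %), Xantphos (5 mol %), NaOt-Bu (10 mol %), MeOH, THF, rt
Reagents that add atoms: bis(pinacolato)diboron, CC1(C)OB(OC1(C)C)B1OC(C)(C)C(C)(C)O1
Why: Copper-catalysed protoboration (syn Cu–B addition, then protonation) places boron on the terminal carbon and gives the (E)-alkenylboronate; the racemic carbinol centre is removed in step 6.

Step 6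
Reactants: 10 (E)-4-(4,4,5,5-tetramethyl-1,3,2-dioxaborolan-2-yl)but-3-en-2-ol
Product: 11 (E)-4-(4,4,5,5-tetramethyl-1,3,2-dioxaborolan-2-yl)but-3-en-2-one
Conditions: MnO2, CH2Cl2, rt
Reagents that add atoms: none
Why: Selective oxidation of an allylic alcohol to the enone, which leaves the C–B bond and the (E) geometry intact.

Step 7
Reactants: 8 triisopropyl{[(1E)-3-{[(tert-butyldimethylsilyl)oxy]methyl}-2-[(2S)-6-methylhept-5-en-2-yl]buta-1,3-dien-1-yl]oxy}silane; 11 (E)-4-(4,4,5,5-tetramethyl-1,3,2-dioxaborolan-2-yl)but-3-en-2-one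
Product: 12 1-[(1S,2S,6R)-6-Bpin-4-(TBSO-methyl)-3-[(2S)-6-methylhept-5-en-2-yl]-2-(TIPSO)cyclohex-3-en-1-yl]ethanone
Conditions: (R)-o-tolyl-CBS-oxazaborolidine (20 mol %), Tf2NH (18 mol %), CH2Cl2, −78 → −40 °C
Reagents that add atoms: none
Why: The protonated oxazaborolidine binds the enone carbonyl of 11 and lowers its LUMO, and diene 8 adds in a concerted but asynchronous normal-demand [4+2] in which C9 (δ to the silyloxy donor, largest HOMO coefficient) bonds first to C8 (β-carbon) and C6 then bonds to C7, so that the acetyl group ends next to C6 and boron next to C9. The closest known reaction types are the cationic oxazaborolidine- or strong chiral Brønsted acid-catalysed enantioselective Diels–Alder reactions of enones with triisopropylsilyloxy dienes, and the use of (E)-β-boryl enones and acrylates as dienophiles that stand for a trans-β-hydroxyvinyl carbonyl unit. The one ring closed is the carbocycle C5–C10, formed by suprafacial [4+2] addition; its tetrasubstituted C5=C10 double bond arises from the central bond of the diene, so no olefin geometry has to be controlled. The cis relation C6–O/C7–acetyl follows from the endo transition state of the (1E)-diene, the trans relation C7/C8 from the (E) geometry of 11, and the absolute sense from the catalyst: in the α-C–H···O binding model for enones the (R)-catalyst should cover the Si face of C7 and leave the Re face open, while the remote C4 centre is a spectator, so the diastereomer ratio should mirror the enantioselectivity of the catalyst. The step needs ortho regiochemistry (secured by the 1-silyloxy group), endo selectivity (secondary overlap with the bound acetyl group) and ring closure instead of Mukaiyama–Michael silyl transfer (secured by the bulky TIPS group and the low temperature).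

Step 8
Reactants: 12 1-[(1S,2S,6R)-6-Bpin-4-(TBSO-methyl)-3-[(2S)-6-methylhept-5-en-2-yl]-2-(TIPSO)cyclohex-3-en-1-yl]ethanone
Product: 13 1-[(1S,2S,6R)-6-Bpin-4-(TBSO-methyl)-3-[(2S)-6-methylhept-5-en-2-yl]-2-(TIPSO)cyclohex-3-en-1-yl]ethenyl trifluoromethanesulfonate
Conditions: KHMDS, THF, −78 °C; PhNTf2, −78 → −40 °C
Reagents that add atoms: N-phenylbis(trifluoromethanesulfonimide), O=S(=O)(N(c1ccccc1)S(=O)(=O)C(F)(F)F)C(F)(F)F
Why: Kinetic deprotonation of the methyl ketone at the unhindered CH3 group and O-triflation give the terminal enol triflate (C11=C13); C7–H is not removed, so neither epimerisation nor β-elimination of the C6 silyloxy group should occur.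

Step 9
Reactants: 13 1-[(1S,2S,6R)-6-Bpin-4-(TBSO-methyl)-3-[(2S)-6-methylhept-5-en-2-yl]-2-(TIPSO)cyclohex-3-en-1-yl]ethenyl trifluoromethanesulfonate
Product: 14 1-[(1S,2S,6R)-6-hydroxy-4-(TBSO-methyl)-3-[(2S)-6-methylhept-5-en-2-yl]-2-(TIPSO)cyclohex-3-en-1-yl]ethenyl trifluoromethanesulfonate
Conditions: NaBO3·4H2O, THF/H2O, 0 °C → rt
Reagents that add atoms: sodium perborate, B(=O)O[O-].[Na+]
Why: Boronate oxidation proceeds by 1,2-migration with retention, so the C8–OH is delivered trans to the C7 substituent; the mild perborate conditions should spare the vinyl triflate and both silyl ethers.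

Step 10
Reactants: 14 1-[(1S,2S,6R)-6-hydroxy-4-(TBSO-methyl)-3-[(2S)-6-methylhept-5-en-2-yl]-2-(TIPSO)cyclohex-3-en-1-yl]ethenyl trifluoromethanesulfonate
Product: 15 (3aS,4S,7aR)-6-(TBSO-methyl)-3-methylidene-5-[(2S)-6-methylhept-5-en-2-yl]-4-(TIPSO)-3a,4,7,7a-tetrahydro-1-benzofuran-2(3H)-one
Conditions: Pd(PPh3)4 (10 mol %), CO (1 atm), n-Bu3N, MeCN, 65 °C
Reagents that add atoms: carbon monoxide, [C-]#[O+]
Why: Oxidative addition of the vinyl triflate, CO insertion and capture of the acyl-palladium by the equatorial C8–OH (intramolecular alkoxycarbonylation of a hydroxy vinyl triflate) should give the trans-fused α-methylene-γ-butyrolactone directly; no stereocentre changes.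

Step 11
Reactants: 15 (3aS,4S,7aR)-6-(TBSO-methyl)-3-methylidene-5-[(2S)-6-methylhept-5-en-2-yl]-4-(TIPSO)-3a,4,7,7a-tetrahydro-1-benzofuran-2(3H)-one
Product: 17 (4S)-4-[(3aS,4S,7aR)-6-(TBSO-methyl)-3-methylidene-2-oxo-4-(TIPSO)-2,3,3a,4,7,7a-hexahydro-1-benzofuran-5-yl]pentanal, via diol 16 (not isolated)
Conditions: OsO4 (2 mol %), NMO (1.1 equiv), acetone/H2O, 0 °C; then NaIO4, THF/H2O (pH 7), 0 °C
Reagents that add atoms: osmium tetroxide (catalytic), O=[Os](=O)(=O)=O; N-methylmorpholine N-oxide, C[N+]1([O-])CCOCC1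
Why: Upjohn dihydroxylation should pick the electron-rich, unhindered trisubstituted side-chain olefin over the hindered tetrasubstituted ring olefin and the electron-poor methylene lactone, and periodate glycol cleavage then gives the C1 aldehyde.

Step 12
Reactants: 17 (4S)-4-[(3aS,4S,7aR)-6-(TBSO-methyl)-3-methylidene-2-oxo-4-(TIPSO)-2,3,3a,4,7,7a-hexahydro-1-benzofuran-5-yl]pentanal
Product: 18 (3aS,4S,7aR)-5-[(2S)-5-hydroxypentan-2-yl]-6-(TBSO-methyl)-3-methylidene-4-(TIPSO)-3a,4,7,7a-tetrahydro-1-benzofuran-2(3H)-one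
Conditions: NaBH4, CeCl3·7H2O, MeOH/THF, −78 °C
Reagents that add atoms: none
Why: Under Luche conditions at −78 °C the aldehyde should undergo 1,2-reduction much faster than conjugate reduction of the α-methylene lactone.

Step 13
Reactants: 18 (3aS,4S,7aR)-5-[(2S)-5-hydroxypentan-2-yl]-6-(TBSO-methyl)-3-methylidene-4-(TIPSO)-3a,4,7,7a-tetrahydro-1-benzofuran-2(3H)-one
Product: 19 (4S)-4-[(3aS,4S,7aR)-6-(TBSO-methyl)-3-methylidene-2-oxo-4-(TIPSO)-2,3,3a,4,7,7a-hexahydro-1-benzofuran-5-yl]pentyl acetate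
Conditions: Ac2O, pyridine, DMAP (cat.), CH2Cl2, 0 °C
Reagents that add atoms: acetic anhydride, CC(=O)OC(C)=O
Why: Standard acetylation of the only free hydroxyl group installs the C1 acetate.

Step 14
Reactants: 19 (4S)-4-[(3aS,4S,7aR)-6-(TBSO-methyl)-3-methylidene-2-oxo-4-(TIPSO)-2,3,3a,4,7,7a-hexahydro-1-benzofuran-5-yl]pentyl acetate
Product: 20 (4S)-4-[(3aS,4S,7aR)-6-(hydroxymethyl)-3-methylidene-2-oxo-4-(TIPSO)-2,3,3a,4,7,7a-hexahydro-1-benzofuran-5-yl]pentyl acetate
Conditions: HF·pyridine, pyridine, THF, 0 °C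
Reagents that add atoms: none
Why: Buffered HF·pyridine should cleave the primary allylic TBS ether far faster than the hindered secondary TIPS ether at C6.

Step 15
Reactants: 20 (4S)-4-[(3aS,4S,7aR)-6-(hydroxymethyl)-3-methylidene-2-oxo-4-(TIPSO)-2,3,3a,4,7,7a-hexahydro-1-benzofuran-5-yl]pentyl acetate
Product: 21 [(3aS,4S,7aR)-5-[(2S)-5-acetoxypentan-2-yl]-3-methylidene-2-oxo-4-(TIPSO)-2,3,3a,4,7,7a-hexahydro-1-benzofuran-6-yl]methyl 2-methylprop-2-enoate
Conditions: methacrylic anhydride, Et3N, DMAP (cat.), CH2Cl2, 0 °C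
Reagents that add atoms: methacrylic anhydride, CC(=C)C(=O)OC(=O)C(C)=C
Why: DMAP-catalysed acylation of the primary allylic alcohol installs the methacrylate while C6–O is still silylated, so neither acylation at C6 nor lactone migration to O6 can compete.

Step 16
Reactants: 21 [(3aS,4S,7aR)-5-[(2S)-5-acetoxypentan-2-yl]-3-methylidene-2-oxo-4-(TIPSO)-2,3,3a,4,7,7a-hexahydro-1-benzofuran-6-yl]methyl 2-methylprop-2-enoate
Product: 22 [(3aR,4S,7aR)-5-[(2S)-5-acetoxypentan-2-yl]-4-hydroxy-3-methylidene-2-oxo-2,3,3a,4,7,7a-hexahydro-1-benzofuran-6-yl]methyl 2-methylprop-2-enoate (CNP0122587.1)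
Conditions: HF·pyridine, THF, 0 °C → rt
Reagents that add atoms: none
Why: Fluoride desilylation under mildly acidic, non-basic conditions frees the C6 hydroxyl last, which should avoid base-induced translactonisation to O6 and Michael addition to the two acrylate units; the C7 descriptor changes from S to R only because the CIP priorities change.

**Compound list**

1 | methyl 2-[(tert-butyldimethylsilyl)oxy]acetate | COC(=O)CO[Si](C)(C)C(C)(C)C | starting material
2 | 1-[(tert-butyldimethylsilyl)oxy]-3-(trimethylsilyl)propan-2-one | CC(C)(C)[Si](C)(C)OCC(=O)C[Si](C)(C)C | intermediate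
3 | (S)-citronellal, (3S)-3,7-dimethyloct-6-enal | O=CC[C@@H](C)CCC=C(C)C | starting material
4 | (E)-N-tert-butyl-(3S)-3,7-dimethyloct-6-en-1-imine | CC(C)(C)/N=C/C[C@@H](C)CCC=C(C)C | intermediate
5 | lithium alkoxide of (3S)-N-tert-butyl-2-[1-(TBSO)-2-hydroxy-3-(trimethylsilyl)propan-2-yl]-3,7-dimethyloct-6-en-1-imine (diastereomer mixture) | [Li+].CC(C)(C)/N=C/C([C@@H](C)CCC=C(C)C)C([O-])(C[Si](C)(C)C)CO[Si](C)(C)C(C)(C)C | intermediate
6 | (3S)-N-tert-butyl-2-[3-(TBSO)prop-1-en-2-yl]-3,7-dimethyloct-6-en-1-imine (C2 epimers) | CC(C)(C)/N=C/C([C@@H](C)CCC=C(C)C)C(=C)CO[Si](C)(C)C(C)(C)C | intermediate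
7 | (3S)-2-[3-[(tert-butyldimethylsilyl)oxy]prop-1-en-2-yl]-3,7-dimethyloct-6-enal (C2 epimers) | O=CC([C@@H](C)CCC=C(C)C)C(=C)CO[Si](C)(C)C(C)(C)C | intermediate
8 | triisopropyl{[(1E)-3-{[(tert-butyldimethylsilyl)oxy]methyl}-2-[(2S)-6-methylhept-5-en-2-yl]buta-1,3-dien-1-yl]oxy}silane | CC(C)[Si](C(C)C)(C(C)C)O/C=C(\[C@@H](C)CCC=C(C)C)C(=C)CO[Si](C)(C)C(C)(C)C | intermediate
9 | but-3-yn-2-ol (racemic) | CC(O)C#C | starting material
10 | (E)-4-(4,4,5,5-tetramethyl-1,3,2-dioxaborolan-2-yl)but-3-en-2-ol (racemic) | CC(O)/C=C/B1OC(C)(C)C(C)(C)O1 | intermediate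
11 | (E)-4-(4,4,5,5-tetramethyl-1,3,2-dioxaborolan-2-yl)but-3-en-2-one | CC(=O)/C=C/B1OC(C)(C)C(C)(C)O1 | intermediate
12 | 1-[(1S,2S,6R)-6-Bpin-4-(TBSO-methyl)-3-[(2S)-6-methylhept-5-en-2-yl]-2-(TIPSO)cyclohex-3-en-1-yl]ethanone | CC(C)(C)[Si](C)(C)OCC1=C([C@@H](C)CCC=C(C)C)[C@@H](O[Si](C(C)C)(C(C)C)C(C)C)[C@@H](C(C)=O)[C@H](B2OC(C)(C)C(C)(C)O2)C1 | intermediate
13 | 1-[(1S,2S,6R)-6-Bpin-4-(TBSO-methyl)-3-[(2S)-6-methylhept-5-en-2-yl]-2-(TIPSO)cyclohex-3-en-1-yl]ethenyl trifluoromethanesulfonate | CC(C)(C)[Si](C)(C)OCC1=C([C@@H](C)CCC=C(C)C)[C@@H](O[Si](C(C)C)(C(C)C)C(C)C)[C@@H](C(=C)OS(=O)(=O)C(F)(F)F)[C@H](B2OC(C)(C)C(C)(C)O2)C1 | intermediate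
14 | 1-[(1S,2S,6R)-6-hydroxy-4-(TBSO-methyl)-3-[(2S)-6-methylhept-5-en-2-yl]-2-(TIPSO)cyclohex-3-en-1-yl]ethenyl trifluoromethanesulfonate | CC(C)(C)[Si](C)(C)OCC1=C([C@@H](C)CCC=C(C)C)[C@@H](O[Si](C(C)C)(C(C)C)C(C)C)[C@@H](C(=C)OS(=O)(=O)C(F)(F)F)[C@H](O)C1 | intermediate
15 | (3aS,4S,7aR)-6-(TBSO-methyl)-3-methylidene-5-[(2S)-6-methylhept-5-en-2-yl]-4-(TIPSO)-3a,4,7,7a-tetrahydro-1-benzofuran-2(3H)-one | CC(C)(C)[Si](C)(C)OCC1=C([C@@H](C)CCC=C(C)C)[C@@H](O[Si](C(C)C)(C(C)C)C(C)C)[C@H]2C(=C)C(=O)O[C@@H]2C1 | intermediate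
16 | (3aS,4S,7aR)-5-[(2S)-5,6-dihydroxy-6-methylheptan-2-yl]-6-(TBSO-methyl)-3-methylidene-4-(TIPSO)-3a,4,7,7a-tetrahydro-1-benzofuran-2(3H)-one (carbinol epimers) | CC(C)(C)[Si](C)(C)OCC1=C([C@@H](C)CCC(O)C(C)(C)O)[C@@H](O[Si](C(C)C)(C(C)C)C(C)C)[C@H]2C(=C)C(=O)O[C@@H]2C1 | intermediate
17 | (4S)-4-[(3aS,4S,7aR)-6-(TBSO-methyl)-3-methylidene-2-oxo-4-(TIPSO)-2,3,3a,4,7,7a-hexahydro-1-benzofuran-5-yl]pentanal | CC(C)(C)[Si](C)(C)OCC1=C([C@@H](C)CCC=O)[C@@H](O[Si](C(C)C)(C(C)C)C(C)C)[C@H]2C(=C)C(=O)O[C@@H]2C1 | intermediate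
18 | (3aS,4S,7aR)-5-[(2S)-5-hydroxypentan-2-yl]-6-(TBSO-methyl)-3-methylidene-4-(TIPSO)-3a,4,7,7a-tetrahydro-1-benzofuran-2(3H)-one | CC(C)(C)[Si](C)(C)OCC1=C([C@@H](C)CCCO)[C@@H](O[Si](C(C)C)(C(C)C)C(C)C)[C@H]2C(=C)C(=O)O[C@@H]2C1 | intermediate
19 | (4S)-4-[(3aS,4S,7aR)-6-(TBSO-methyl)-3-methylidene-2-oxo-4-(TIPSO)-2,3,3a,4,7,7a-hexahydro-1-benzofuran-5-yl]pentyl acetate | CC(C)(C)[Si](C)(C)OCC1=C([C@@H](C)CCCOC(C)=O)[C@@H](O[Si](C(C)C)(C(C)C)C(C)C)[C@H]2C(=C)C(=O)O[C@@H]2C1 | intermediate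
20 | (4S)-4-[(3aS,4S,7aR)-6-(hydroxymethyl)-3-methylidene-2-oxo-4-(TIPSO)-2,3,3a,4,7,7a-hexahydro-1-benzofuran-5-yl]pentyl acetate | OCC1=C([C@@H](C)CCCOC(C)=O)[C@@H](O[Si](C(C)C)(C(C)C)C(C)C)[C@H]2C(=C)C(=O)O[C@@H]2C1 | intermediate
21 | [(3aS,4S,7aR)-5-[(2S)-5-acetoxypentan-2-yl]-3-methylidene-2-oxo-4-(TIPSO)-2,3,3a,4,7,7a-hexahydro-1-benzofuran-6-yl]methyl 2-methylprop-2-enoate | C=C(C)C(=O)OCC1=C([C@@H](C)CCCOC(C)=O)[C@@H](O[Si](C(C)C)(C(C)C)C(C)C)[C@H]2C(=C)C(=O)O[C@@H]2C1 | intermediate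
22 | [(3aR,4S,7aR)-5-[(2S)-5-acetoxypentan-2-yl]-4-hydroxy-3-methylidene-2-oxo-2,3,3a,4,7,7a-hexahydro-1-benzofuran-6-yl]methyl 2-methylprop-2-enoate | C=C(C)C(=O)OCC1=C([C@@H](C)CCCOC(C)=O)[C@@H](O)[C@H]2C(=C)C(=O)O[C@@H]2C1 | target

**Step count and risks**

Total step count: 16 (one step for ketone 2, two for dienophile 11, thirteen on the main line).
Longest linear sequence: 13 steps from (S)-citronellal (steps 2, 3, 4 and 7–16).

Steps most likely to fail:

1. Step 7. The catalyst may discriminate the two faces of the enone poorly or in the opposite sense to the binding model. The acid may also cleave the silyl dienol ether or divert the reaction into an open-chain Mukaiyama–Michael product by silyl transfer. Fallback: catalyst control is given up in favour of an internal resolution. Diene 8 and enone 11 are heated without catalyst (toluene, 90 °C, BHT). The thermal endo, ortho cycloaddition should give 12 together with its ring-diastereomer 1-[(1R,2R,6S)-6-Bpin-4-(TBSO-methyl)-3-[(2S)-6-methylhept-5-en-2-yl]-2-(TIPSO)cyclohex-3-en-1-yl]ethanone F1. Because the C4 centre from citronellal makes the two face adducts diastereomers, they are separated by chromatography, and the route continues from 12.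

2. Step 3. The aza-enolate may deprotonate the enolisable α-silyl ketone instead of adding to it. The β,γ-unsaturated aldehyde may also slip into conjugation during hydrolysis, which would cost the regiocontrol of step 4. Fallback: the C10 unit is brought in as a pyruvate, which has only one enolisable γ-position. Lithiated 4 is added to ethyl pyruvate and the adduct is hydrolysed and dehydrated with aqueous oxalic acid to ethyl (4S)-3-formyl-2,4,8-trimethylnona-2,7-dienoate F2. TIPSOTf/Et3N gives ethyl (3E,4S)-4,8-dimethyl-2-methylidene-3-{[(triisopropylsilyl)oxy]methylidene}non-7-enoate F3, which is kept cold and reduced at once with DIBAL-H (CH2Cl2, −78 °C) to (3E,4S)-4,8-dimethyl-2-methylidene-3-{[(triisopropylsilyl)oxy]methylidene}non-7-en-1-ol F4. Silylation with TBSCl/imidazole returns to 8.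

3. Step 8. Enolisation towards C7 would lead to β-elimination of the C6 silyloxy group and on to aromatisation, and the amide base may complex the boronate. Fallback: the ketone is turned into a vinyl halide without enolate chemistry. Ketone 12 is condensed with hydrazine hydrate (EtOH) to the hydrazone of 12 F5. Barton iodination (I2, tetramethylguanidine, THF, 0 °C) gives 2-{[(1S,2S,6R)-6-Bpin-5-(1-iodoethenyl)-4-(TIPSO)-3-[(2S)-6-methylhept-5-en-2-yl]cyclohex-2-en-1-yl]}-type vinyl iodide, that is the 1-iodoethenyl analogue of 13 F6. Perborate oxidation gives the 1-iodoethenyl analogue of 14 F7, and Pd(PPh3)4/CO/n-Bu3N cyclocarbonylation of this hydroxy vinyl iodide returns to 15.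

**Further compounds**

F1 | step 7 | 1-[(1R,2R,6S)-6-Bpin-4-(TBSO-methyl)-3-[(2S)-6-methylhept-5-en-2-yl]-2-(TIPSO)cyclohex-3-en-1-yl]ethanone | CC(C)(C)[Si](C)(C)OCC1=C([C@@H](C)CCC=C(C)C)[C@H](O[Si](C(C)C)(C(C)C)C(C)C)[C@H](C(C)=O)[C@@H](B2OC(C)(C)C(C)(C)O2)C1
F2 | step 3 | ethyl (4S)-3-formyl-2,4,8-trimethylnona-2,7-dienoate (E/Z mixture) | CCOC(=O)C(C)=C(C=O)[C@@H](C)CCC=C(C)C
F3 | step 3 | ethyl (3E,4S)-4,8-dimethyl-2-methylidene-3-{[(triisopropylsilyl)oxy]methylidene}non-7-enoate | CCOC(=O)C(=C)C(=C/O[Si](C(C)C)(C(C)C)C(C)C)/[C@@H](C)CCC=C(C)C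
F4 | step 3 | (3E,4S)-4,8-dimethyl-2-methylidene-3-{[(triisopropylsilyl)oxy]methylidene}non-7-en-1-ol | OCC(=C)C(=C/O[Si](C(C)C)(C(C)C)C(C)C)/[C@@H](C)CCC=C(C)C
F5 | step 8 | hydrazone of 12, 1-[(1R,2S,6R)-6-Bpin-4-(TBSO-methyl)-3-[(2S)-6-methylhept-5-en-2-yl]-2-(TIPSO)cyclohex-3-en-1-yl]ethanone hydrazone | CC(C)(C)[Si](C)(C)OCC1=C([C@@H](C)CCC=C(C)C)[C@@H](O[Si](C(C)C)(C(C)C)C(C)C)[C@@H](C(C)=NN)[C@H](B2OC(C)(C)C(C)(C)O2)C1
F6 | step 8 | 1-iodoethenyl analogue of 13, (1S,2S,6R)-1-(1-iodoethenyl)-6-Bpin-4-(TBSO-methyl)-3-[(2S)-6-methylhept-5-en-2-yl]-2-(TIPSO)cyclohex-3-ene | CC(C)(C)[Si](C)(C)OCC1=C([C@@H](C)CCC=C(C)C)[C@@H](O[Si](C(C)C)(C(C)C)C(C)C)[C@@H](C(=C)I)[C@H](B2OC(C)(C)C(C)(C)O2)C1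
F7 | step 8 | 1-iodoethenyl analogue of 14, (1R,5S,6S)-6-(1-iodoethenyl)-3-(TBSO-methyl)-4-[(2S)-6-methylhept-5-en-2-yl]-5-(TIPSO)cyclohex-3-en-1-ol | CC(C)(C)[Si](C)(C)OCC1=C([C@@H](C)CCC=C(C)C)[C@@H](O[Si](C(C)C)(C(C)C)C(C)C)[C@@H](C(=C)I)[C@H](O)C1
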